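**Retrosynthetic overview**

- Feature: ring A is a resorcinol with oxygens on C1 and C3 and hydrogens on C2, C4 and C6. Its only carbon substituent, the C17 chain (benzylic C1'), sits on C5, meta to both oxygens. A 3-substituted cyclobutenone and an oxygen-substituted ethyne give exactly this 1,3,5-pattern.
- Last disconnection: the aryl O–Si(iPr)3 and the C12' O–SiMe2tBu ethers, both cleaved by fluoride in one operation.
- Key disconnection: ring A (the only ring, built late) from the chain-bearing cyclobutenone and (triisopropylsilyloxy)ethyne. C1–C2 and C3–C4 come from a ketene–alkyne [2+2] step, and C1–C6 closes by 6π electrocyclisation.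
- Cyclobutenone: from 3-ethoxycyclobut-2-en-1-one and the Grignard reagent of the C17 bromide. The two Z-alkenes come from one semihydrogenation of a diyne, and C1'–C7' from acetylide alkylation with 1,7-dibromoheptane.
- C12': from (R)-epichlorohydrin, opened first by butynyllithium (C13'–C14') and then, as the derived epoxide, by a silylpropargyl anion (C10'–C11'). The siloxyethyne comes from acetylene by oxygenation and O-silylation.

Key step: step 10

Remark on the chemistry: (triisopropylsilyloxy)ethyne is the least documented member of the 1-siloxyalkyne family; it is assumed to survive a quick filtration through basic alumina and is made fresh and used at once in excess.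

**Route**

Step 1
Reactants: 1 but-1-yne, 2 (R)-epichlorohydrin
Product: 4 (R)-1-chlorohept-4-yn-2-ol, via but-1-ynyllithium 3 (not isolated)
Conditions: n-BuLi, THF, −78 °C; BF3·OEt2; then 2, −78 °C
Reagents that add atoms: none
Why: Yamaguchi–Hirao alkynylation, in which the lithium acetylide–BF3 pair opens the epoxide at its CH2 carbon much faster than it displaces chloride, so the C–O bond at the stereocentre is untouched and the configuration of 2 is carried into 4.

Step 2
Reactants: 4 (R)-1-chlorohept-4-yn-2-ol
Product: 5 (R)-2-(pent-2-yn-1-yl)oxirane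
Conditions: K2CO3, MeOH, rt; careful concentration (volatile)
Reagents that add atoms: none
Why: Intramolecular Williamson closure of the chlorohydrin moves the epoxide to the former CH2Cl carbon without touching the C–O bond of the stereocentre.

Step 3
Reactants: 5 (R)-2-(pent-2-yn-1-yl)oxirane, 6 1-(trimethylsilyl)prop-1-yne
Product: 8 (S)-1-(trimethylsilyl)deca-1,7-diyn-5-ol, via lithiated silylpropyne 7 (not isolated)
Conditions: 6, n-BuLi, THF, −78 °C; then 5, BF3·OEt2, −78 °C
Reagents that add atoms: none
Why: BF3-assisted epoxide opening by the propargylic carbon of the lithiated silylpropyne (the silyl group blocks the allenyl terminus) forms C10'–C11' at the epoxide CH2, so the carbinol configuration is retained and only its descriptor changes to S because the priorities of the two arms change.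

Step 4
Reactants: 8 (S)-1-(trimethylsilyl)deca-1,7-diyn-5-ol
Product: 9 (S)-5-(tert-butyldimethylsilyloxy)-1-(trimethylsilyl)deca-1,7-diyne
Conditions: TBSCl, imidazole, DMF, rt
Reagents that add atoms: tert-butyldimethylsilyl chloride, CC(C)(C)[Si](C)(C)Cl
Why: Imidazole-promoted silylation of a secondary alcohol masks the C12' hydroxyl for the organometallic steps that follow.

Step 5
Reactants: 9 (S)-5-(tert-butyldimethylsilyloxy)-1-(trimethylsilyl)deca-1,7-diyne
Product: 10 (S)-5-(tert-butyldimethylsilyloxy)deca-1,7-diyne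
Conditions: K2CO3 (cat.), MeOH, rt
Reagents that add atoms: none
Why: Base-catalysed methanolysis cleaves the alkynyl C–Si bond selectively, and the secondary silyl ether is stable to these conditions.

Step 6
Reactants: 10 (S)-5-(tert-butyldimethylsilyloxy)deca-1,7-diyne, 11 1,7-dibromoheptane
Product: 13 (S)-1-bromo-12-(tert-butyldimethylsilyloxy)heptadeca-8,14-diyne, via lithium alkynide 12 (not isolated)
Conditions: n-BuLi, THF, −78 °C; DMPU; 11 (4 equiv), −78 °C to rt
Reagents that add atoms: none
Why: SN2 alkylation of the lithium acetylide with a primary bromide in a dipolar cosolvent attaches C1'–C7', and the excess of the dibromide (recovered) suppresses double alkylation and leaves the terminal bromide for step 8.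

Step 7
Reactants: 13 (S)-1-bromo-12-(tert-butyldimethylsilyloxy)heptadeca-8,14-diyne
Product: 14 (8Z,12S,14Z)-1-bromo-12-(tert-butyldimethylsilyloxy)heptadeca-8,14-diene
Conditions: H2 (1 atm), Pd/CaCO3 poisoned with Pb(OAc)2, quinoline, hexane–EtOAc, rt, stopped at 2 equiv H2
Reagents that add atoms: none
Why: Lindlar semihydrogenation adds hydrogen syn to both alkynes on the poisoned palladium surface, so both alkenes should form with Z geometry while the alkyl bromide and silyl ether are inert.

Step 8
Reactants: 14 (8Z,12S,14Z)-1-bromo-12-(tert-butyldimethylsilyloxy)heptadeca-8,14-diene, 15 3-ethoxycyclobut-2-en-1-one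
Product: 18 3-[(8Z,12S,14Z)-12-(tert-butyldimethylsilyloxy)heptadeca-8,14-dien-1-yl]cyclobut-2-en-1-one, via Grignard reagent 16 (not isolated), via cyclobutenol adduct 17 (not isolated)
Conditions: Mg, THF, 40 °C; then 15, THF, −78 to 0 °C; then 1 M HCl, 0 °C, 20 min
Reagents that add atoms: water, O
Why: Grignard 1,2-addition to the carbonyl of the vinylogous ester followed by acid hydrolysis of the 3-ethoxycyclobutenol (1,3-carbonyl transposition with loss of ethanol) is the standard entry to 3-alkylcyclobutenones, and brief cold dilute acid should spare the secondary TBS ether.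

Step 9
Reactants: 19 acetylene
Product: 22 (triisopropylsilyloxy)ethyne, via ethynyllithium 20 (not isolated), via lithium ethynolate 21 (not isolated)
Conditions: 19 (excess), n-BuLi, THF, −78 °C; t-BuOOLi (from t-BuOOH and LiN(SiMe3)2), −78 to −20 °C; TIPSOTf, −78 to 0 °C; pentane, basic alumina
Reagents that add atoms: tert-butyl hydroperoxide, CC(C)(C)OO; triisopropylsilyl trifluoromethanesulfonate, CC(C)[Si](OS(=O)(=O)C(F)(F)F)(C(C)C)C(C)C
Why: Electrophilic oxygenation of a lithium acetylide by t-BuOOLi to the ynolate followed by O-silylation is the standard route to 1-siloxyalk-1-ynes, applied here to the parent acetylide, and the hard, hindered silyl triflate is expected to react at oxygen and not at carbon.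

Step 10
Reactants: 18 3-[(8Z,12S,14Z)-12-(tert-butyldimethylsilyloxy)heptadeca-8,14-dien-1-yl]cyclobut-2-en-1-one, 22 (triisopropylsilyloxy)ethyne
Product: 27 5-[(8Z,12S,14Z)-12-(tert-butyldimethylsilyloxy)heptadeca-8,14-dien-1-yl]-3-(triisopropylsilyloxy)phenol, via vinylketene 23 (not isolated), via 4-alkenylcyclobutenone 24 (not isolated), via dienylketene 25 (not isolated), via cyclohexadienone 26 (not isolated)
Conditions: 22 (2–3 equiv), toluene, sealed tube, argon, 80 °C, then 110 °C
Reagents that add atoms: none
Why: Thermal 4π electrocyclic opening of 18 gives vinylketene 23, whose ketene C=C adds the electron-rich siloxyalkyne in a [2+2] cycloaddition to give 24; a second 4π opening gives dienylketene 25, a thermal disrotatory 6π electrocyclisation closes ring A at C1–C6 to give 26, and tautomerisation gives phenol 27. This is the Danheiser benzannulation, known for cyclobutenones with alkoxyalkynes and 1-siloxyalk-1-ynes, of which the siloxyethyne is the unsubstituted member. The [2+2] step forms C1–C2 and C3–C4, so the alkyne carbons become C2 and C3 and the four cyclobutenone carbons become C1, C4, C5 and C6. No stereocentre remains in the product (the sp3 ring carbon of 24 becomes planar again), and the neutral thermal conditions leave C12', the TBS ether and both Z-alkenes untouched. The selectivity needed is the orientation of the [2+2] step: the nucleophilic unsubstituted alkyne carbon bonds to the electrophilic ketene carbonyl carbon, which places both oxygens meta to the chain, and because the cyclobutenone carries one substituent at C3 only the 1,3,5-pattern can result. The excess of 22 is meant to outrun dimerisation of the vinylketene and its capture by the product phenol.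

Step 11
Reactants: 27 5-[(8Z,12S,14Z)-12-(tert-butyldimethylsilyloxy)heptadeca-8,14-dien-1-yl]-3-(triisopropylsilyloxy)phenol
Product: 28 5-[(8Z,12S,14Z)-12-hydroxyheptadeca-8,14-dien-1-yl]benzene-1,3-diol (CNP0134801.1)
Conditions: Bu4NF (3 equiv), THF, 0 °C to rt; aqueous NH4Cl work-up
Reagents that add atoms: none
Why: Fluoride-mediated desilylation cleaves the aryl triisopropylsilyl ether and the secondary TBS ether in one operation without touching the Z-alkenes or the C12' configuration.

**Compound list**

1 | but-1-yne | CCC#C | starting material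
2 | (R)-epichlorohydrin | C1[C@@H](O1)CCl | starting material
3 | but-1-yn-1-yllithium | CCC#C[Li] | intermediate
4 | (R)-1-chlorohept-4-yn-2-ol | CCC#CC[C@@H](O)CCl | intermediate
5 | (R)-2-(pent-2-yn-1-yl)oxirane | CCC#CC[C@@H]1CO1 | intermediate
6 | 1-(trimethylsilyl)prop-1-yne | CC#C[Si](C)(C)C | starting material
7 | [3-(trimethylsilyl)prop-2-yn-1-yl]lithium | [Li]CC#C[Si](C)(C)C | intermediate
8 | (S)-1-(trimethylsilyl)deca-1,7-diyn-5-ol | CCC#CC[C@@H](O)CCC#C[Si](C)(C)C | intermediate
9 | (S)-5-(tert-butyldimethylsilyloxy)-1-(trimethylsilyl)deca-1,7-diyne | CCC#CC[C@@H](O[Si](C)(C)C(C)(C)C)CCC#C[Si](C)(C)C | intermediate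
10 | (S)-5-(tert-butyldimethylsilyloxy)deca-1,7-diyne | CCC#CC[C@@H](O[Si](C)(C)C(C)(C)C)CCC#C | intermediate
11 | 1,7-dibromoheptane | BrCCCCCCCBr | starting material
12 | [(S)-5-(tert-butyldimethylsilyloxy)deca-1,7-diyn-1-yl]lithium | CCC#CC[C@@H](O[Si](C)(C)C(C)(C)C)CCC#C[Li] | intermediate
13 | (S)-1-bromo-12-(tert-butyldimethylsilyloxy)heptadeca-8,14-diyne | CCC#CC[C@@H](O[Si](C)(C)C(C)(C)C)CCC#CCCCCCCCBr | intermediate
14 | (8Z,12S,14Z)-1-bromo-12-(tert-butyldimethylsilyloxy)heptadeca-8,14-diene | CC/C=C\C[C@@H](O[Si](C)(C)C(C)(C)C)CC/C=C\CCCCCCCBr | intermediate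
15 | 3-ethoxycyclobut-2-en-1-one | CCOC1=CC(=O)C1 | starting material
16 | [(8Z,12S,14Z)-12-(tert-butyldimethylsilyloxy)heptadeca-8,14-dien-1-yl]magnesium bromide | CC/C=C\C[C@@H](O[Si](C)(C)C(C)(C)C)CC/C=C\CCCCCCC[Mg]Br | intermediate
17 | 1-[(8Z,12S,14Z)-12-(tert-butyldimethylsilyloxy)heptadeca-8,14-dien-1-yl]-3-ethoxycyclobut-2-en-1-ol (both C1 epimers) | CC/C=C\C[C@@H](O[Si](C)(C)C(C)(C)C)CC/C=C\CCCCCCCC1(O)CC(OCC)=C1 | intermediate
18 | 3-[(8Z,12S,14Z)-12-(tert-butyldimethylsilyloxy)heptadeca-8,14-dien-1-yl]cyclobut-2-en-1-one | CC/C=C\C[C@@H](O[Si](C)(C)C(C)(C)C)CC/C=C\CCCCCCCC1=CC(=O)C1 | intermediate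
19 | acetylene | C#C | starting material
20 | ethynyllithium | [Li]C#C | intermediate
21 | lithium ethynolate | [Li]OC#C | intermediate
22 | (triisopropylsilyloxy)ethyne | C#CO[Si](C(C)C)(C(C)C)C(C)C | intermediate
23 | 3-[(8Z,12S,14Z)-12-(tert-butyldimethylsilyloxy)heptadeca-8,14-dien-1-yl]buta-1,3-dien-1-one | CC/C=C\C[C@@H](O[Si](C)(C)C(C)(C)C)CC/C=C\CCCCCCCC(=C)C=C=O | intermediate
24 | 4-[(10Z,14S,16Z)-14-(tert-butyldimethylsilyloxy)nonadeca-1,10,16-trien-2-yl]-3-(triisopropylsilyloxy)cyclobut-2-en-1-one (both C4 epimers) | CC/C=C\C[C@@H](O[Si](C)(C)C(C)(C)C)CC/C=C\CCCCCCCC(=C)C1C(=O)C=C1O[Si](C(C)C)(C(C)C)C(C)C | intermediate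
25 | (3E)-5-[(8Z,12S,14Z)-12-(tert-butyldimethylsilyloxy)heptadeca-8,14-dien-1-yl]-3-(triisopropylsilyloxy)hexa-1,3,5-trien-1-one | CC/C=C\C[C@@H](O[Si](C)(C)C(C)(C)C)CC/C=C\CCCCCCCC(=C)/C=C(O[Si](C(C)C)(C(C)C)C(C)C)\C=C=O | intermediate
26 | 5-[(8Z,12S,14Z)-12-(tert-butyldimethylsilyloxy)heptadeca-8,14-dien-1-yl]-3-(triisopropylsilyloxy)cyclohexa-2,4-dien-1-one | CC/C=C\C[C@@H](O[Si](C)(C)C(C)(C)C)CC/C=C\CCCCCCCC1=CC(O[Si](C(C)C)(C(C)C)C(C)C)=CC(=O)C1 | intermediate
27 | 5-[(8Z,12S,14Z)-12-(tert-butyldimethylsilyloxy)heptadeca-8,14-dien-1-yl]-3-(triisopropylsilyloxy)phenol | CC/C=C\C[C@@H](O[Si](C)(C)C(C)(C)C)CC/C=C\CCCCCCCc1cc(O)cc(O[Si](C(C)C)(C(C)C)C(C)C)c1 | intermediate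
28 | 5-[(8Z,12S,14Z)-12-hydroxyheptadeca-8,14-dien-1-yl]benzene-1,3-diol | CC/C=C\C[C@@H](O)CC/C=C\CCCCCCCc1cc(O)cc(O)c1 | target

**Step count**

Total steps: 11. Longest linear sequence: 10 steps (steps 1 to 8, 10 and 11); step 9 is a one-step branch.

**Steps most likely to fail**

1. Step 10.
   - What may go wrong: the terminal siloxyalkyne may rearrange to the silylketene by a 1,3-shift of silicon from oxygen to carbon, or oligomerise, before the cyclobutenone opens. The vinylketene would then dimerise or acylate the product phenol.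
   - Fallback (gives up the annulation, sets out from 14, comes back at 28): purchased 5-bromoresorcinol is silylated (TBSCl, imidazole, DMF) to 1-bromo-3,5-bis(tert-butyldimethylsilyloxy)benzene F1. Grignard reagent 16, made from 14 as in step 8, is transmetalated with ZnCl2 to [(8Z,12S,14Z)-12-(tert-butyldimethylsilyloxy)heptadeca-8,14-dien-1-yl]zinc chloride F2. A Negishi coupling of F2 and F1 (Pd(OAc)2, SPhos, THF, rt to 50 °C) should give 5-[(8Z,12S,14Z)-12-(tert-butyldimethylsilyloxy)heptadeca-8,14-dien-1-yl]-1,3-bis(tert-butyldimethylsilyloxy)benzene F3. Bu4NF in THF then removes the three silyl groups to give 28.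

2. Step 9.
   - What may go wrong: silylation of the unhindered ynolate on carbon instead of oxygen (leading to the silylketene), disproportionation of ethynyllithium on warming before it is oxygenated, or loss of the labile product during isolation.
   - Fallback (changes the alkyne partner and the end game, sets out from 18, comes back at 28): methoxyethyne F4 is made by elimination from purchased chloroacetaldehyde dimethyl acetal with NaNH2 in liquid NH3. Heated with 18 (toluene, sealed tube, 80 °C), the same benzannulation in its alkoxyalkyne form should give 5-[(8Z,12S,14Z)-12-(tert-butyldimethylsilyloxy)heptadeca-8,14-dien-1-yl]-3-methoxyphenol F5. Bu4NF removes the TBS ether to give 5-[(8Z,12S,14Z)-12-hydroxyheptadeca-8,14-dien-1-yl]-3-methoxyphenol F6. The aryl methyl ether is then cleaved with MeMgI (neat, 160 °C), a method tolerated by alkene-bearing resorcinol methyl ethers, to give 28.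

3. Step 3.
   - What may go wrong: attack through the allenyl terminus of the ambident anion, or removal of the propargylic proton next to the epoxide with ring opening to an enynol.
   - Fallback (replaces the propargyl anion by an allyl unit that is later turned into the alkyne, sets out from 5, comes back at 10): opening of 5 with allylmagnesium bromide and catalytic CuI (THF, −30 °C) gives (S)-dec-1-en-7-yn-5-ol F7. Silylation (TBSCl, imidazole, DMF) gives (S)-5-(tert-butyldimethylsilyloxy)dec-1-en-7-yne F8. Lemieux–Johnson cleavage of the terminal alkene (catalytic OsO4, NaIO4, 2,6-lutidine, dioxane–water), which spares the alkyne, gives (S)-4-(tert-butyldimethylsilyloxy)non-6-ynal F9. Ohira–Bestmann homologation (dimethyl (1-diazo-2-oxopropyl)phosphonate, K2CO3, MeOH) then gives 10.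

**Further compounds**

F1 | step 10 | 1-bromo-3,5-bis(tert-butyldimethylsilyloxy)benzene | Brc1cc(O[Si](C)(C)C(C)(C)C)cc(O[Si](C)(C)C(C)(C)C)c1
F2 | step 10 | [(8Z,12S,14Z)-12-(tert-butyldimethylsilyloxy)heptadeca-8,14-dien-1-yl]zinc chloride | CC/C=C\C[C@@H](O[Si](C)(C)C(C)(C)C)CC/C=C\CCCCCCC[Zn]Cl
F3 | step 10 | 5-[(8Z,12S,14Z)-12-(tert-butyldimethylsilyloxy)heptadeca-8,14-dien-1-yl]-1,3-bis(tert-butyldimethylsilyloxy)benzene | CC/C=C\C[C@@H](O[Si](C)(C)C(C)(C)C)CC/C=C\CCCCCCCc1cc(O[Si](C)(C)C(C)(C)C)cc(O[Si](C)(C)C(C)(C)C)c1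
F4 | step 9 | methoxyethyne | COC#C
F5 | step 9 | 5-[(8Z,12S,14Z)-12-(tert-butyldimethylsilyloxy)heptadeca-8,14-dien-1-yl]-3-methoxyphenol | CC/C=C\C[C@@H](O[Si](C)(C)C(C)(C)C)CC/C=C\CCCCCCCc1cc(O)cc(OC)c1
F6 | step 9 | 5-[(8Z,12S,14Z)-12-hydroxyheptadeca-8,14-dien-1-yl]-3-methoxyphenol | CC/C=C\C[C@@H](O)CC/C=C\CCCCCCCc1cc(O)cc(OC)c1
F7 | step 3 | (S)-dec-1-en-7-yn-5-ol | CCC#CC[C@@H](O)CCC=C
F8 | step 3 | (S)-5-(tert-butyldimethylsilyloxy)dec-1-en-7-yne | CCC#CC[C@@H](O[Si](C)(C)C(C)(C)C)CCC=C
F9 | step 3 | (S)-4-(tert-butyldimethylsilyloxy)non-6-ynal | CCC#CC[C@@H](O[Si](C)(C)C(C)(C)C)CCC=O
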